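In a one-step world Q and E give one product, and the charge tells the yield. This flask has more steps, and two charges are compared.

| flask | Q | E | time |
|---|---|---|---|
| winter | 0.050 M | 0.0490 M | 20 s |
| dawn | 0.050 M | 0.0640 M | 20 s |

    2 Q → Q2 (k1 = 0.277 /M/s)
    E + Q.E → E.Q.E (k2 = 0.690 /M/s)
    Q + E → Q.E (k3 = 9.49 /M/s)
    Q + E → X, rate k4*[Q] as long as [E] is above zero (k4 = 1.03 /s)

- in percentages every species weighs as the Q in it: one Q2 counts as two
- where a step has two of a species, its rate is k times that concentration squared, and two are used at each turn
- run time (winter): 20 s

* which of these there is most of at the end, counted by the Q in it, winter (X / Q / E.Q.E / Q.E)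
* which of these there is most of at the end, counted by the Q in it, dawn (X / Q / E.Q.E / Q.E)
* amount of the one of these that there is most of at the end, in percent of the Q charged, winter
* amount of the one of these that there is most of at the end, in percent of the Q charged, dawn

*Which exit does a Q take?* There are two exits, and each uses one Q and one E. Ring closure takes Q at 1.03 /s. Linking takes it at 9.49 /M/s times the free E. The crossover level is 2.17: the free E, as a fraction of the Q charged, at which both exits run equal. Call the crossover level h and the free E, in that fraction, e.

*What do you freeze?* Free Q minus free E, because each exit takes one of each.

*That is the weak spot. Q2 takes Q without E, and E.Q.E takes E without Q.* At the start Q goes to Q2 at 0.0277 /s per Q, far less than the 1.50 /s through the exits in winter. The constant for E.Q.E, 0.690 /M/s, is far less than that for linking, 9.49 /M/s. I drop both.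

*The yield, then?* At level e, the share h/(h+e) of what reacts goes to X. Summed as e falls, X is h ln((h+start)/(h+end)).

*Where does e end?* In winter it starts at 0.980, below the Q charge, so E is the limiting reagent and I take e down to zero. That gives 80.9%. At dawn it starts at 1.28, above the Q charge, so I stop e at 0.280. That gives 74.3%.

*And the leader?* The crossover level stands above e from the start, so the ring exit runs ahead. I name X for winter and X for dawn.

The forecast says X at 80.6% in winter and X at 73.4% at dawn, where “excess E pushes more Q into links”. My two yields lie slightly above its two.

The flask gives X at 80.6% in winter and X at 73.5% at dawn. At the end of the dawn flask, 19% of the charged E is still free. A neighbour of dawn is charged with 0.016 M of E, so e starts at 0.320, below the Q charge. Taking e to zero with the crossover level 2.17 gives 29.9% of X. That neighbour ends with E at 0%, Q at 49.3% and X at 29.8%.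

The numbers of this flask were chosen freely; no experiment stands behind them.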